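**Plan**

- Quinic numbering is used throughout: C1 is the carbinol carbon carrying CO2H, C3 the free OH, C4 the malonate, C5 the caffeate. C1 is a quaternary, oxygen-bearing carboxyl carbon lying between the two methylenes C2 and C6; this is the imprint a 2-acyloxyacrolein leaves when it adds across butadiene.
- Retrosynthetic cuts, in order: the C4–O malonyl and C5–O caffeoyl ester bonds; the C3/C4 oxygens back to a C3=C4 alkene and O5 back to a γ-lactone from the C1 carboxyl; finally the ring bonds C1–C6 and C2–C3.
- Forward: the acyloxyacrolein is made from a dioxanone and the [4+2] closes the only carbocycle. The lactone bridge is then built and used for elimination and osmylation. O3 is capped as a PMB ether while the lactone still locks the chair; then follow lactone opening, C5 caffeate, C4 malonate and one acidolysis.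
- Stereochemistry: C1 comes from a chiral binaphthyl diammonium catalyst in the cycloaddition. C5, C4 and C3 are relayed from C1 (cis lactonisation onto C5, anti bromide, dihydroxylation on the face away from the bridge).

Key step: step 3

Assumption: the (S)-diamine is written as the catalyst antipode that exposes the dienophile face leading to (S)-5; if the sense of induction is the opposite, the equally available (R)-diamine is used and nothing else changes. PMB = 4-methoxybenzyl.

**Route**

Step 1
Reactants: 1 2,2-dimethyl-1,3-dioxan-5-one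
Product: 2 2,2-dimethyl-4H-1,3-dioxin-5-yl benzoate
Conditions: KN(SiMe3)2, THF, −78 °C; BzCl, −78 → 0 °C
Reagents that add atoms: benzoyl chloride, O=C(Cl)c1ccccc1
Why: The dissociated potassium enolate of the α,α'-dioxygenated ketone is a hard nucleophile and should be acylated on oxygen by the acid chloride (enolate O-acylation) to give the enol benzoate.

Step 2
Reactants: 2 2,2-dimethyl-4H-1,3-dioxin-5-yl benzoate
Product: 3 2-(benzoyloxy)acrolein (3-oxoprop-1-en-2-yl benzoate)
Conditions: toluene, 110 °C, BHT (trace), acetone distilled off; used at once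
Reagents that add atoms: none
Why: Thermal retro-hetero-Diels–Alder fragmentation of the 4H-1,3-dioxin expels acetone and unveils the 2-acyloxy enal, the standard access to this dienophile class.

Step 3
Reactants: 3 2-(benzoyloxy)acrolein; 4 buta-1,3-diene
Product: 5 (S)-1-formylcyclohex-3-en-1-yl benzoate
Conditions: (S)-1,1'-binaphthyl-2,2'-diamine (10 mol%), Tf2NH (19 mol%), buta-1,3-diene (5 equiv), EtCN, −40 → −20 °C, sealed vessel; aqueous work-up
Reagents that add atoms: none
Why: One primary ammonium group of the diammonium salt condenses reversibly with the aldehyde of 3 to an iminium ion whose lowered LUMO is attacked by s-cis butadiene in a concerted suprafacial [4+2] cycloaddition, and hydrolysis of the product iminium returns the catalyst. The closest known reaction type is the chiral primary ammonium salt catalysed enantioselective Diels–Alder reaction of α-acyloxyacroleins with dienes. The six-membered carbocycle closes by intermolecular [4+2] cycloaddition, both σ-bonds (C1–C6 and C2–C3 in target numbering) forming in one event and leaving the C4=C5 alkene. The single new stereocentre, quaternary C1, is controlled by the binaphthyl backbone of the iminium, which screens one π-face of the dienophile while the acyloxy carbonyl, hydrogen-bonded to the second ammonium group, fixes its conformation. Only facial selectivity is required, because the symmetric diene removes every regiochemical and endo/exo question.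

Step 4
Reactants: 5 (S)-1-formylcyclohex-3-en-1-yl benzoate
Product: 6 (S)-1-(benzoyloxy)cyclohex-3-ene-1-carboxylic acid
Conditions: NaClO2, NaH2PO4, 2-methylbut-2-ene, t-BuOH/H2O, 0 °C → rt
Reagents that add atoms: sodium chlorite, [Na+].[O-]Cl=O
Why: Pinnick oxidation converts the aldehyde into the acid through its chlorous acid adduct, while the excess trisubstituted alkene traps hypochlorous acid so that the ring alkene survives and the quaternary centre, having no α-hydrogen, cannot epimerise.

Step 5
Reactants: 6 (S)-1-(benzoyloxy)cyclohex-3-ene-1-carboxylic acid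
Product: 7 (1S,4R,5R)-4-bromo-7-oxo-6-oxabicyclo[3.2.1]octan-1-yl benzoate (lactone O on C5, Br on C4 trans to it)
Conditions: Br2, NaHCO3, H2O/CH2Cl2, 0 °C, dark
Reagents that add atoms: bromine, BrBr
Why: Bromolactonisation, in which the carboxylate opens the bromonium ion formed on the opposite face in the 5-exo sense at C5, so the new C5–O bond is necessarily cis to the C1 carboxyl carbon and the C4 bromide is anti to it, both centres being dictated by C1.

Step 6
Reactants: 7 (1S,4R,5R)-4-bromo-7-oxo-6-oxabicyclo[3.2.1]octan-1-yl benzoate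
Product: 8 (1S,5R)-7-oxo-6-oxabicyclo[3.2.1]oct-3-en-1-yl benzoate
Conditions: DBU, toluene, 100 °C
Reagents that add atoms: none
Why: E2 dehydrobromination in which the axial C4 bromide is antiperiplanar only to the axial C3 hydrogen, elimination towards the bridgehead C5 being excluded by Bredt's rule, so the C3=C4 alkene should form alone.

Step 7
Reactants: 8 (1S,5R)-7-oxo-6-oxabicyclo[3.2.1]oct-3-en-1-yl benzoate
Product: 9 (1S,3R,4R,5R)-3,4-dihydroxy-7-oxo-6-oxabicyclo[3.2.1]octan-1-yl benzoate (1-O-benzoyl-1,5-quinide)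
Conditions: OsO4 (2 mol%), N-methylmorpholine N-oxide, acetone/H2O, rt; Na2SO3 quench
Reagents that add atoms: osmium tetroxide, O=[Os](=O)(=O)=O; N-methylmorpholine N-oxide, C[N+]1([O-])CCOCC1; water, O
Why: Upjohn dihydroxylation adds both oxygens suprafacially to the alkene face not covered by the two-atom lactone bridge, which places O3 and O4 cis to each other and trans to O5.

Step 8
Reactants: 9 1-O-benzoyl-1,5-quinide
Product: 11 (1S,3R,4R,5R)-4-hydroxy-3-[(4-methoxybenzyl)oxy]-7-oxo-6-oxabicyclo[3.2.1]octan-1-yl benzoate, via 3,4-O-dibutylstannylene acetal 10 (not isolated)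
Conditions: Bu2SnO, toluene, reflux (−H2O); then PMBCl, Bu4NI (cat.), toluene, 80 °C
Reagents that add atoms: 4-methoxybenzyl chloride, COc1ccc(CCl)cc1; dibutyltin oxide, CCCC[Sn](=O)CCCC (tin carried only by 10)
Why: Stannylene acetal mediated monoalkylation of a cis-diol goes to the equatorial oxygen, and in the lactone-locked chair O3 is equatorial and next to a methylene whereas O4 is axial beside the bridgehead, so the ether should form at O3.

Step 9
Reactants: 11 3-O-PMB-1-O-benzoyl-1,5-quinide
Product: 12 3-O-(4-methoxybenzyl)-(−)-quinic acid (1-OH, 3-OPMB, 4-OH cis; 5-OH trans)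
Conditions: LiOH·H2O (5 equiv), THF/MeOH/H2O, rt → 40 °C; then 1 M HCl, 0 °C, pH 3
Reagents that add atoms: lithium hydroxide, [Li+].[OH-]; water, O
Why: Saponification opens the strained γ-lactone and cleaves the tertiary benzoate, while the PMB ether is inert to base and no stereocentre carries an acidic hydrogen.

Step 10
Reactants: 12 3-O-(4-methoxybenzyl)-(−)-quinic acid
Product: 13 4-methoxybenzyl 3-O-(4-methoxybenzyl)-(−)-quinate
Conditions: PMBCl (1.1 equiv), KHCO3, Bu4NI (cat.), DMF, rt
Reagents that add atoms: 4-methoxybenzyl chloride, COc1ccc(CCl)cc1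
Why: SN2 alkylation of the carboxylate under bicarbonate, a base too weak to deprotonate the three alcohols, should give the acid-labile ester chemoselectively.

Step 11
Reactants: 14 caffeic acid
Product: 15 4-methoxybenzyl (E)-3-[3,4-bis(4-methoxybenzyloxy)phenyl]acrylate
Conditions: PMBCl (3.3 equiv), K2CO3, Bu4NI (cat.), DMF, 60 °C, Ar
Reagents that add atoms: 4-methoxybenzyl chloride, COc1ccc(CCl)cc1
Why: Exhaustive Williamson alkylation of the two phenoxides and the carboxylate masks the catechol against oxidation and against self-acylation in the coupling.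

Step 12
Reactants: 15 4-methoxybenzyl (E)-3-[3,4-bis(4-methoxybenzyloxy)phenyl]acrylate
Product: 16 (E)-3-[3,4-bis(4-methoxybenzyloxy)phenyl]acrylic acid
Conditions: LiOH·H2O, THF/MeOH/H2O, 50 °C; then 1 M HCl, 0 °C, pH 3
Reagents that add atoms: lithium hydroxide, [Li+].[OH-]
Why: Saponification removes only the ester, since aryl PMB ethers are stable to hydroxide and the E alkene is not touched.

Step 13
Reactants: 13 4-methoxybenzyl 3-O-(4-methoxybenzyl)-(−)-quinate; 16 (E)-3-[3,4-bis(4-methoxybenzyloxy)phenyl]acrylic acid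
Product: 17 4-methoxybenzyl 5-O-[(E)-3,4-bis(4-methoxybenzyloxy)cinnamoyl]-3-O-(4-methoxybenzyl)-(−)-quinate
Conditions: DCC (1.1 equiv), DMAP (0.1 equiv), CH2Cl2, −20 → 0 °C
Reagents that add atoms: none
Why: Steglich esterification should pick the equatorial C5 hydroxyl, which has a methylene neighbour, over the C4 hydroxyl wedged between the axial O3 ether and C5 and over the tertiary C1 hydroxyl.

Step 14
Reactants: 17 the C5 caffeate; 18 Meldrum's acid
Product: 19 4-methoxybenzyl 5-O-[(E)-3,4-bis(4-methoxybenzyloxy)cinnamoyl]-4-O-(carboxyacetyl)-3-O-(4-methoxybenzyl)-(−)-quinate (malonic half ester on O4)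
Conditions: Meldrum's acid (1.5 equiv), toluene, 85 °C
Reagents that add atoms: none
Why: Alcoholysis of Meldrum's acid, in which the only free secondary hydroxyl attacks a ring carbonyl and the ring opens with loss of acetone, delivers the malonic half ester directly under neutral conditions that do not promote acyl migration.

Step 15
Reactants: 19 the fully protected malonate
Product: 20 5-O-[(E)-caffeoyl]-4-O-malonyl-(−)-quinic acid, (1S,3R,4R,5R) in quinic numbering (CNP0286789.1)
Conditions: TFA/CH2Cl2 (1:4), pentamethylbenzene (10 equiv), 0 °C → rt; reversed-phase chromatography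
Reagents that add atoms: none
Why: Acidolysis cleaves the four PMB groups (two aryl ethers, one alkyl ether, one ester) through the 4-methoxybenzyl cation, which pentamethylbenzene traps irreversibly, while the three carboxylic esters are stable to anhydrous acid and no lactone can form because O5 is acylated and O3 is trans to the carboxyl.

**Compound list**

1 | 2,2-dimethyl-1,3-dioxan-5-one | CC1(C)OCC(=O)CO1 | starting material
2 | 2,2-dimethyl-4H-1,3-dioxin-5-yl benzoate | CC1(C)OCC(OC(=O)c2ccccc2)=CO1 | intermediate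
3 | 2-(benzoyloxy)acrolein | C=C(C=O)OC(=O)c1ccccc1 | intermediate
4 | buta-1,3-diene | C=CC=C | starting material
5 | (S)-1-formylcyclohex-3-en-1-yl benzoate | O=C[C@]1(OC(=O)c2ccccc2)CCC=CC1 | intermediate
6 | (S)-1-(benzoyloxy)cyclohex-3-ene-1-carboxylic acid | O=C(O)[C@]1(OC(=O)c2ccccc2)CCC=CC1 | intermediate
7 | (1S,4R,5R)-4-bromo-7-oxo-6-oxabicyclo[3.2.1]octan-1-yl benzoate | O=C1O[C@@H]2C[C@@]1(OC(=O)c3ccccc3)CC[C@H]2Br | intermediate
8 | (1S,5R)-7-oxo-6-oxabicyclo[3.2.1]oct-3-en-1-yl benzoate | O=C1O[C@@H]2C[C@@]1(OC(=O)c3ccccc3)CC=C2 | intermediate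
9 | (1S,3R,4R,5R)-3,4-dihydroxy-7-oxo-6-oxabicyclo[3.2.1]octan-1-yl benzoate | O=C1O[C@@H]2C[C@@]1(OC(=O)c3ccccc3)C[C@@H](O)[C@H]2O | intermediate
10 | 3,4-O-dibutylstannylene acetal of 9 | O=C1O[C@@H]2C[C@@]1(OC(=O)c3ccccc3)C[C@@H](O[Sn](CCCC)(CCCC)O4)[C@H]24 | intermediate
11 | (1S,3R,4R,5R)-4-hydroxy-3-[(4-methoxybenzyl)oxy]-7-oxo-6-oxabicyclo[3.2.1]octan-1-yl benzoate | O=C1O[C@@H]2C[C@@]1(OC(=O)c3ccccc3)C[C@@H](OCc3ccc(OC)cc3)[C@H]2O | intermediate
12 | 3-O-(4-methoxybenzyl)-(−)-quinic acid | O[C@@H]1[C@H](OCc2ccc(OC)cc2)C[C@@](O)(C(=O)O)C[C@H]1O | intermediate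
13 | 4-methoxybenzyl 3-O-(4-methoxybenzyl)-(−)-quinate | O[C@@H]1[C@H](OCc2ccc(OC)cc2)C[C@@](O)(C(=O)OCc2ccc(OC)cc2)C[C@H]1O | intermediate
14 | caffeic acid | O=C(O)/C=C/c1ccc(O)c(O)c1 | starting material
15 | 4-methoxybenzyl (E)-3-[3,4-bis(4-methoxybenzyloxy)phenyl]acrylate | COc1ccc(COC(=O)/C=C/c2ccc(OCc3ccc(OC)cc3)c(OCc3ccc(OC)cc3)c2)cc1 | intermediate
16 | (E)-3-[3,4-bis(4-methoxybenzyloxy)phenyl]acrylic acid | O=C(O)/C=C/c1ccc(OCc2ccc(OC)cc2)c(OCc2ccc(OC)cc2)c1 | intermediate
17 | 4-methoxybenzyl 5-O-[(E)-3,4-bis(4-methoxybenzyloxy)cinnamoyl]-3-O-(4-methoxybenzyl)-(−)-quinate | O[C@@H]1[C@H](OCc2ccc(OC)cc2)C[C@@](O)(C(=O)OCc2ccc(OC)cc2)C[C@H]1OC(=O)/C=C/c1ccc(OCc2ccc(OC)cc2)c(OCc2ccc(OC)cc2)c1 | intermediate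
18 | Meldrum's acid (2,2-dimethyl-1,3-dioxane-4,6-dione) | CC1(C)OC(=O)CC(=O)O1 | starting material
19 | 4-methoxybenzyl 5-O-[(E)-3,4-bis(4-methoxybenzyloxy)cinnamoyl]-4-O-(carboxyacetyl)-3-O-(4-methoxybenzyl)-(−)-quinate | O=C(O)CC(=O)O[C@@H]1[C@H](OCc2ccc(OC)cc2)C[C@@](O)(C(=O)OCc2ccc(OC)cc2)C[C@H]1OC(=O)/C=C/c1ccc(OCc2ccc(OC)cc2)c(OCc2ccc(OC)cc2)c1 | intermediate
20 | 5-O-[(E)-caffeoyl]-4-O-malonyl-(−)-quinic acid | O=C(O)CC(=O)O[C@@H]1[C@H](O)C[C@@](O)(C(=O)O)C[C@H]1OC(=O)/C=C/c1ccc(O)c(O)c1 | target

**Step count and risks**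

Total steps: 15. Longest linear sequence: 13 (steps 1–10, 13, 14, 15); steps 11 and 12 prepare the caffeoyl donor.

Steps most likely to fail:

Step 3. Butadiene is a sluggish diene, so the iminium may react slowly, the acrolein 3 may polymerise under the strongly acidic salt, and face discrimination may be weaker than with cyclic dienes. The fallback gives up catalytic induction for classical resolution. It sets out from 3 and 4, which are heated without catalyst (toluene, 110 °C, sealed tube, BHT) to the racemic aldehyde rac-1-formylcyclohex-3-en-1-yl benzoate F1. Pinnick oxidation as in step 4 gives the racemic acid rac-1-(benzoyloxy)cyclohex-3-ene-1-carboxylic acid F2. Crystallisation with 1-phenylethylamine (whichever enantiomer gives the less soluble salt of the S acid) should give 1-phenylethylammonium (S)-1-(benzoyloxy)cyclohex-3-ene-1-carboxylate F3. Acidification returns to the route at 6.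

Step 13. The danger is acylation at O4 as well as O5, double acylation, or DMAP-promoted shuttling of the cinnamoyl group between the trans-diequatorial O5 and O4. The fallback replaces kinetic discrimination by explicit masking of O4 and sets out from 11.
- Dihydropyran and PPTS in CH2Cl2 should give the 4-O-tetrahydropyran-2-yl ether of 11 F4, as a mixture of acetal epimers.
- Hydrolysis as in step 9, acidified only to pH 4, gives 3-O-PMB-4-O-(tetrahydropyran-2-yl)quinic acid F5.
- Alkylation as in step 10 gives its 4-methoxybenzyl ester F6.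
- Coupling with 16 as in step 13, now with a single secondary hydroxyl, gives the 5-O-cinnamoyl-4-O-(tetrahydropyran-2-yl) ester F7.
- AcOH/THF/H2O at 45 °C removes the acetal without touching PMB groups and returns to the route at 17.

Step 14. The flanked O4 hydroxyl may acylate slowly, and prolonged heating risks decarboxylation of the half ester or acylation of the tertiary O1. The fallback sets out from 17 and replaces thermal alcoholysis by carbodiimide activation of a protected malonate. Commercial mono-tert-butyl malonate, DCC and catalytic DMAP in CH2Cl2 at 0 °C should give the C4 tert-butyl malonate diester of 17 F8. The acidolysis of step 15 also cleaves the tert-butyl ester, so the fallback returns to the route at 20.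

Further compounds
F1 | step 3 | rac-1-formylcyclohex-3-en-1-yl benzoate | O=CC1(OC(=O)c2ccccc2)CCC=CC1
F2 | step 3 | rac-1-(benzoyloxy)cyclohex-3-ene-1-carboxylic acid | O=C(O)C1(OC(=O)c2ccccc2)CCC=CC1
F3 | step 3 | 1-phenylethylammonium (S)-1-(benzoyloxy)cyclohex-3-ene-1-carboxylate (configuration of the amine not encoded in the SMILES) | O=C([O-])[C@]1(OC(=O)c2ccccc2)CCC=CC1.CC([NH3+])c1ccccc1
F4 | step 13 | (1S,3R,4R,5R)-3-[(4-methoxybenzyl)oxy]-7-oxo-4-(tetrahydropyran-2-yloxy)-6-oxabicyclo[3.2.1]octan-1-yl benzoate (acetal carbon unassigned) | O=C1O[C@@H]2C[C@@]1(OC(=O)c3ccccc3)C[C@@H](OCc3ccc(OC)cc3)[C@H]2OC3CCCCO3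
F5 | step 13 | 3-O-(4-methoxybenzyl)-4-O-(tetrahydropyran-2-yl)-(−)-quinic acid | O1CCCCC1O[C@@H]2[C@H](OCc3ccc(OC)cc3)C[C@@](O)(C(=O)O)C[C@H]2O
F6 | step 13 | 4-methoxybenzyl 3-O-(4-methoxybenzyl)-4-O-(tetrahydropyran-2-yl)-(−)-quinate | O1CCCCC1O[C@@H]2[C@H](OCc3ccc(OC)cc3)C[C@@](O)(C(=O)OCc3ccc(OC)cc3)C[C@H]2O
F7 | step 13 | 4-methoxybenzyl 5-O-[(E)-3,4-bis(4-methoxybenzyloxy)cinnamoyl]-3-O-(4-methoxybenzyl)-4-O-(tetrahydropyran-2-yl)-(−)-quinate | O1CCCCC1O[C@@H]2[C@H](OCc3ccc(OC)cc3)C[C@@](O)(C(=O)OCc3ccc(OC)cc3)C[C@H]2OC(=O)/C=C/c2ccc(OCc3ccc(OC)cc3)c(OCc3ccc(OC)cc3)c2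
F8 | step 14 | 4-methoxybenzyl 5-O-[(E)-3,4-bis(4-methoxybenzyloxy)cinnamoyl]-4-O-[(tert-butoxycarbonyl)acetyl]-3-O-(4-methoxybenzyl)-(−)-quinate | CC(C)(C)OC(=O)CC(=O)O[C@@H]1[C@H](OCc2ccc(OC)cc2)C[C@@](O)(C(=O)OCc2ccc(OC)cc2)C[C@H]1OC(=O)/C=C/c1ccc(OCc2ccc(OC)cc2)c(OCc2ccc(OC)cc2)c1
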